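## Retrosynthetic overview

1. The C6 chloride is installed last from the 6-epi alcohol (inversion). The ten-membered ring is closed at C9–C10 by a SmI2 ketyl–enone radical cyclisation of seco aldehyde 24, which also sets C9, C10 and C11.
2. Compound 24 comes from Sonogashira union (C4–C5) of ring A alkyne 11 with bromovinyl lactone 20, cis semi-reduction, and acid unmasking of the enone and the aldehyde.
3. Ring A (11): catalytic asymmetric Diels–Alder reaction of a 1-butanoyloxy-3-siloxy diene with (E)-3-bromo-2-methylacrolein (sets C1, C14), then ethynylation/acetylation at C2.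
4. Lactone 20: tetronic acid plus 2-bromoacrolein by asymmetric vinylogous aldol (C6, C7), C8–C9 by dioxolanyl radical addition, C17 by enolate methylation.
5. Ring order: the six-membered ring and the γ-lactone are made first, separately; the ten-membered ring is made last.

Numbering: briarane numbering of the target is used for every intermediate: C1 (quaternary, C15 methyl), C2 (OAc), C3=C4, C5(=C16), C6 (Cl), C7 (lactone O), C8 (OH), C9 (OAc), C10, C11 (C20 methyl), C12 (C=O), C13, C14 (butanoate), C17 (C18 methyl), C19 (lactone C=O); β is the face of the C15 methyl.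

Assumption: pent-1-yn-3-one and 2-bromoacrolein are bought as such.

Assumption: the two chiral boron catalysts are named for the sense of induction expected from their published facial models; the mirror-image catalyst is used if the sense proves opposite.

## Route

Step 1
Reactants: 1 pent-1-yn-3-one; 2 butanoic acid
Product: 3 (E)-3-oxopent-1-en-1-yl butanoate
Conditions: N-methylmorpholine (10 mol%), CH2Cl2, 0 °C to rt
Reagents that add atoms: none
Why: Amine-catalysed conjugate addition of the carboxylic acid to the ynone (oxa-Michael addition) gives the thermodynamically favoured (E)-β-acyloxy enone, so the C14 butanoate is in place from the first step.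

Step 2
Reactants: 3 (E)-3-oxopent-1-en-1-yl butanoate
Product: 4 (1E,3Z)-3-[(triisopropylsilyl)oxy]penta-1,3-dien-1-yl butanoate
Conditions: i-Pr3SiOTf, Et3N, Et2O, 0 °C
Reagents that add atoms: triisopropylsilyl trifluoromethanesulfonate (CC(C)[Si](C(C)C)(C(C)C)OS(=O)(=O)C(F)(F)F)
Why: Soft enolisation of the ethyl ketone with a silyl triflate and Et3N (silyl enol ether formation) gives the (Z)-enol ether, that is the 1-acyloxy-3-siloxy diene whose terminal methyl points outward in the s-cis form.

Step 3
Reactants: 5 methacrolein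
Product: 7 (E)-3-bromo-2-methylprop-2-enal, via dibromide 6 (not isolated)
Conditions: Br2, CH2Cl2, −78 °C; then Et3N, 0 °C
Reagents that add atoms: bromine (BrBr)
Why: Bromine adds across the enal and Et3N removes HBr from the dibromide (bromination–dehydrobromination) to give the conjugated, thermodynamically preferred (E)-β-bromo enal.

Step 4
Reactants: 4 siloxy diene; 7 (E)-3-bromo-2-methylprop-2-enal
Product: 8 ring A aldehyde (1S,4R,5S,6R)-5-bromo-6-formyl-4,6-dimethyl-3-[(triisopropylsilyl)oxy]cyclohex-2-en-1-yl butanoate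
Conditions: (S)-3,3-diphenyl-1-(2-methylphenyl)tetrahydro-1H,3H-pyrrolo[1,2-c][1,3,2]oxazaborole (20 mol%) with HN(SO2CF3)2 (18 mol%), CH2Cl2, −78 °C
Reagents that add atoms: none
Why: Catalytic enantioselective Diels–Alder reaction in which the 1-acyloxy and 3-siloxy groups both send the nucleophilic diene terminus (C11) to the enal β-carbon (C10), the endo-formyl transition state puts the C14 oxygen cis to the formyl group on the quaternary C1, the (E)-enal keeps Br trans to CHO, and the aryl group of the protonated oxazaborolidine shields one enal face so that C1 and C14 are set in the absolute sense of the target (C10 and C11 are erased later).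

Step 5
Reactants: 8 ring A aldehyde; 9 ethynylmagnesium bromide
Product: 11 ring A alkyne (1S,4R,5S,6R)-6-[(1S)-1-acetoxyprop-2-yn-1-yl]-5-bromo-4,6-dimethyl-3-[(triisopropylsilyl)oxy]cyclohex-2-en-1-yl butanoate, via bromomagnesium alkoxide 10 (not isolated)
Conditions: THF, −78 °C; then Ac2O, −78 to 0 °C
Reagents that add atoms: acetic anhydride (CC(=O)OC(C)=O)
Why: 1,2-Addition of the Grignard reagent to the neopentyl aldehyde under Felkin–Anh/1,3-anti control (attack anti to the bromine-bearing C10 and past the C1 methyl, carbonyl turned toward the β-oxygen at C14) sets the 2S carbinol, and the magnesium alkoxide is acetylated in the same flask before oxetane formation or acyl migration can intervene.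

Step 6
Reactants: 12 tetronic acid; 13 2-bromoacrolein
Product: 16 (5S)-5-[(1S)-2-bromo-1-hydroxyprop-2-en-1-yl]-4-hydroxyfuran-2(5H)-one, via bis-silyloxyfuran 14 (not isolated), via bis-silyl aldol adduct 15 (not isolated)
Conditions: t-BuMe2SiOTf (2.1 equiv), Et3N, CH2Cl2, 0 °C; then 13, (S)-2-butyl-4-(1H-indol-3-ylmethyl)-3-(4-methylphenyl)sulfonyl-1,3,2-oxazaborolidin-5-one (20 mol%), EtCN, −78 °C; then 1 M HCl, MeOH, 0 °C
Reagents that add atoms: none
Why: Double silylation gives a cyclic Chan-type bis(silyloxy)diene that attacks the aldehyde through its terminal carbon (C7) in a vinylogous Mukaiyama aldol reaction, the open antiperiplanar transition state giving the threo adduct (C6–O and C7–O syn in the zigzag chain) while the chiral boron Lewis acid bound to 2-bromoacrolein fixes the absolute configuration of C6 and C7, and acid then strips both silyl groups.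

Step 7
Reactants: 16 hydroxyallyl tetronic acid
Product: 17 (5S)-5-[(1S)-2-bromo-1-(methoxymethoxy)prop-2-en-1-yl]-4-(methoxymethoxy)furan-2(5H)-one
Conditions: MeOCH2Cl (3 equiv), i-Pr2NEt, CH2Cl2, 0 °C to rt
Reagents that add atoms: chloromethyl methyl ether (COCCl)
Why: O-Alkylation (Williamson type) of the vinylogous acid oxygen and of the secondary alcohol gives two methoxymethyl ethers that survive the later aqueous acid and locks the tetronate as its 4-alkoxy butenolide.

Step 8
Reactants: 17 bis(methoxymethyl) tetronate; 18 1,3-dioxolane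
Product: 19 (4S,5S)-5-[(1S)-2-bromo-1-(methoxymethoxy)prop-2-en-1-yl]-4-(1,3-dioxolan-2-yl)-4-(methoxymethoxy)dihydrofuran-2(3H)-one
Conditions: (n-Bu4N)4[W10O32] (2 mol%), 1,3-dioxolane/MeCN (1:1), 390 nm LED, rt
Reagents that add atoms: none
Why: Photocatalytic hydrogen-atom transfer from 1,3-dioxolane gives the nucleophilic 2-dioxolanyl radical, which adds to the β-carbon C8 of the β-alkoxy butenolide (Giese reaction, as in decatungstate additions to β,β-disubstituted enones and photo-additions to 5-substituted furanones) on the face anti to the C7 side chain, so the fully substituted C8 is formed with C9 at the aldehyde oxidation level and trans to C6.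

Step 9
Reactants: 19 dioxolanyl lactone
Product: 20 (3R,4S,5S)-5-[(1S)-2-bromo-1-(methoxymethoxy)prop-2-en-1-yl]-4-(1,3-dioxolan-2-yl)-4-(methoxymethoxy)-3-methyldihydrofuran-2(3H)-one
Conditions: LiN(SiMe3)2, THF, −78 °C; then MeI, −78 to −40 °C
Reagents that add atoms: iodomethane (CI)
Why: Lactone enolate alkylation in which iodomethane approaches C17 on the face opposite the branched dioxolanyl group of the neighbouring C8, giving the 17-methyl trans to C9, which is also the thermodynamically preferred epimer.

Step 10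
Reactants: 11 ring A alkyne; 20 bromovinyl lactone
Product: 21 enyne (C4–C5 coupling product of 11 and 20)
Conditions: Pd(PPh3)4 (5 mol%), CuI (10 mol%), i-Pr2NH, THF, rt
Reagents that add atoms: none
Why: Sonogashira coupling of the terminal alkyne with the 1,1-disubstituted vinyl bromide forms the C4–C5 bond and leaves the secondary alkyl bromide, the esters and all stereocentres untouched.

Step 11
Reactants: 21 enyne
Product: 22 (3Z)-diene
Conditions: Zn dust activated with Cu(OAc)2 and AgNO3, MeOH/H2O (1:1), 40 °C
Reagents that add atoms: none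
Why: Activated zinc reduces only the triple bond of a conjugated enyne and stops at the cis alkene (Boland-type semi-reduction), which gives the 3Z olefin next to the 5(16)-methylene.

Step 12
Reactants: 22 (3Z)-diene
Product: 24 seco enone aldehyde, via bromo ketone 23 (not isolated)
Conditions: 1 M aq. HCl, THF, 40 °C; then Et3N, CH2Cl2, 0 °C
Reagents that add atoms: water (O)
Why: Acid hydrolysis of the silyl enol ether and of the dioxolane (the methoxymethyl ethers need stronger acid) frees the C12 ketone and the C9 aldehyde, and Et3N then removes HBr from the β-bromo ketone through C11 (E1cB elimination, far faster than loss of the β-butanoate) to give the 2-methyl enone.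

Step 13
Reactants: 24 seco enone aldehyde
Product: 25 macrocyclic alcohol (9-O-deacetyl-6-dechloro-6-epi-6,8-bis(methoxymethoxy) analogue of ptilosarcone)
Conditions: SmI2 (3 equiv), THF/MeOH (20:1), −78 °C, slow addition of 24 (2 mM final); then aq. NH4Cl
Reagents that add atoms: none
Why: Proposed new method: SmI2 reduces the aldehyde to a samarium ketyl radical that adds to the enone β-carbon C10 and closes the ten-membered ring (closest known reactions: SmI2 ketyl–enone and ketyl–olefin cyclisations to five- to eight-membered rings and SmI2 pinacol macrocyclisations), attack anti to the pseudo-axial C1–C2 bond giving the trans ring fusion (C9 on the β face), the staggered approach with H-9 between C1 and C11 and the chain anti to C1 setting C9, and protonation of the trivalent samarium enolate by MeOH on the α face, anti to C9, fixing C11.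

Step 14
Reactants: 25 macrocyclic alcohol
Product: 26 macrocyclic 9-acetate
Conditions: Ac2O, 4-(dimethylamino)pyridine (cat.), pyridine, CH2Cl2, 0 °C to rt
Reagents that add atoms: acetic anhydride (CC(=O)OC(C)=O)
Why: Esterification of the only free hydroxyl gives the 9-acetate and draws any 9,12-hemiketal back to the open keto form.

Step 15
Reactants: 26 macrocyclic 9-acetate
Product: 27 6-dechloro-6-epi-6-hydroxyptilosarcone
Conditions: Me2BBr, CH2Cl2, −78 °C; then aq. NaHCO3
Reagents that add atoms: none
Why: Bromodimethylborane cleaves both methoxymethyl ethers at low temperature (Lewis-acid-mediated acetal cleavage) without touching the three esters, the β-acyloxy ketone or the epimerisable C11.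

Step 16
Reactants: 27 6-dechloro-6-epi-6-hydroxyptilosarcone
Product: 28 ptilosarcone
Conditions: PPh3, hexachloroacetone, CH2Cl2, 0 °C
Reagents that add atoms: hexachloroacetone (O=C(C(Cl)(Cl)Cl)C(Cl)(Cl)Cl)
Why: The secondary allylic alcohol is converted into the chloride by SN2 displacement of its alkoxyphosphonium ion (Appel-type reaction under neutral conditions) with inversion at C6 and little allylic transposition, while the tertiary 8-hydroxyl does not react.

## Compound list

1 | pent-1-yn-3-one | C#CC(=O)CC | starting material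
2 | butanoic acid | CCCC(=O)O | starting material
3 | (E)-3-oxopent-1-en-1-yl butanoate | CCCC(=O)O/C=C/C(=O)CC | intermediate
4 | (1E,3Z)-3-[(triisopropylsilyl)oxy]penta-1,3-dien-1-yl butanoate | CCCC(=O)O/C=C/C(O[Si](C(C)C)(C(C)C)C(C)C)=C/C | intermediate
5 | methacrolein (2-methylprop-2-enal) | C=C(C)C=O | starting material
6 | 2,3-dibromo-2-methylpropanal (racemic) | O=CC(C)(Br)CBr | intermediate
7 | (E)-3-bromo-2-methylprop-2-enal | O=C/C(C)=C/Br | intermediate
8 | ring A aldehyde: (1S,4R,5S,6R)-5-bromo-6-formyl-4,6-dimethyl-3-[(triisopropylsilyl)oxy]cyclohex-2-en-1-yl butanoate (formyl cis to butanoyloxy; Br trans to formyl; ring C6/C1/C3/C4/C5 = briarane C1/C14/C12/C11/C10) | O=C[C@]1(C)[C@H]([C@H](C)C(O[Si](C(C)C)(C(C)C)C(C)C)=C[C@@H]1OC(=O)CCC)Br | intermediate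
9 | ethynylmagnesium bromide | C#C[Mg]Br | starting material
10 | bromomagnesium alkoxide of the (S)-ethynyl carbinol formed from 8 | C#C[C@H](O[Mg]Br)[C@]1(C)[C@H]([C@H](C)C(O[Si](C(C)C)(C(C)C)C(C)C)=C[C@@H]1OC(=O)CCC)Br | intermediate
11 | ring A alkyne: (1S,4R,5S,6R)-6-[(1S)-1-acetoxyprop-2-yn-1-yl]-5-bromo-4,6-dimethyl-3-[(triisopropylsilyl)oxy]cyclohex-2-en-1-yl butanoate | C#C[C@H](OC(C)=O)[C@]1(C)[C@H]([C@H](C)C(O[Si](C(C)C)(C(C)C)C(C)C)=C[C@@H]1OC(=O)CCC)Br | intermediate
12 | tetronic acid (4-hydroxyfuran-2(5H)-one) | OC1=CC(=O)OC1 | starting material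
13 | 2-bromoacrolein (2-bromoprop-2-enal) | C=C(Br)C=O | starting material
14 | 2,4-bis{[tert-butyl(dimethyl)silyl]oxy}furan | CC(C)(C)[Si](C)(C)Oc1coc(O[Si](C)(C)C(C)(C)C)c1 | intermediate
15 | (5S)-5-[(1S)-2-bromo-1-{[tert-butyl(dimethyl)silyl]oxy}prop-2-en-1-yl]-4-{[tert-butyl(dimethyl)silyl]oxy}furan-2(5H)-one | C=C(Br)[C@@H](O[Si](C)(C)C(C)(C)C)[C@@H]1OC(=O)C=C1O[Si](C)(C)C(C)(C)C | intermediate
16 | (5S)-5-[(1S)-2-bromo-1-hydroxyprop-2-en-1-yl]-4-hydroxyfuran-2(5H)-one (threo; ring carbon = C7 as in the target; carbinol carbon = C6 with the configuration opposite to the C–Cl centre of the target) | C=C(Br)[C@@H](O)[C@@H]1OC(=O)C=C1O | intermediate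
17 | (5S)-5-[(1S)-2-bromo-1-(methoxymethoxy)prop-2-en-1-yl]-4-(methoxymethoxy)furan-2(5H)-one | C=C(Br)[C@@H](OCOC)[C@@H]1OC(=O)C=C1OCOC | intermediate
18 | 1,3-dioxolane | C1COCO1 | starting material
19 | (4S,5S)-5-[(1S)-2-bromo-1-(methoxymethoxy)prop-2-en-1-yl]-4-(1,3-dioxolan-2-yl)-4-(methoxymethoxy)dihydrofuran-2(3H)-one (dioxolanyl trans to the C5 side chain) | C=C(Br)[C@@H](OCOC)[C@@H]1OC(=O)C[C@@]1(OCOC)C2OCCO2 | intermediate
20 | (3R,4S,5S)-5-[(1S)-2-bromo-1-(methoxymethoxy)prop-2-en-1-yl]-4-(1,3-dioxolan-2-yl)-4-(methoxymethoxy)-3-methyldihydrofuran-2(3H)-one (3-methyl trans to dioxolanyl) | C=C(Br)[C@@H](OCOC)[C@@H]1OC(=O)[C@H](C)[C@@]1(OCOC)C2OCCO2 | intermediate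
21 | enyne: 11 and 20 joined C4–C5 (but-1-en-3-yne with the ring A carbinol acetate on C3 and the lactone carbinol on C5; stereocentres as in 11 and 20) | C=C(C#C[C@H](OC(C)=O)[C@]2(C)[C@H]([C@H](C)C(O[Si](C(C)C)(C(C)C)C(C)C)=C[C@@H]2OC(=O)CCC)Br)[C@@H](OCOC)[C@@H]1OC(=O)[C@H](C)[C@@]1(OCOC)C3OCCO3 | intermediate
22 | (3Z)-diene: 21 with the triple bond reduced to the cis C3=C4 alkene | C=C(/C=C\[C@H](OC(C)=O)[C@]2(C)[C@H]([C@H](C)C(O[Si](C(C)C)(C(C)C)C(C)C)=C[C@@H]2OC(=O)CCC)Br)[C@@H](OCOC)[C@@H]1OC(=O)[C@H](C)[C@@]1(OCOC)C3OCCO3 | intermediate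
23 | bromo ketone aldehyde: 22 with the C12 ketone and the C9 aldehyde unmasked, C10–Br still present | C=C(/C=C\[C@H](OC(C)=O)[C@]2(C)[C@H]([C@H](C)C(=O)C[C@@H]2OC(=O)CCC)Br)[C@@H](OCOC)[C@@H]1OC(=O)[C@H](C)[C@@]1(OCOC)C=O | intermediate
24 | seco enone aldehyde: ring A 2-methylcyclohex-2-enone (C10=C11) with the 14-butanoate and the (2S,3Z)-diene chain on C1, linked to the 6,8-bis(methoxymethoxy) lactone that carries the C9 aldehyde | C=C(/C=C\[C@H](OC(C)=O)[C@]2(C)C=C(C)C(=O)C[C@@H]2OC(=O)CCC)[C@@H](OCOC)[C@@H]1OC(=O)[C@H](C)[C@@]1(OCOC)C=O | intermediate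
25 | macrocyclic alcohol: 9-O-deacetyl-6-dechloro-6-epi-6,8-bis(methoxymethoxy) analogue of ptilosarcone (ring fusion, C9, C10, C11 as in the target) | C=C1/C=C\[C@H](OC(C)=O)[C@]2(C)[C@H]([C@@H](C)C(=O)C[C@@H]2OC(=O)CCC)[C@H](O)[C@]2(OCOC)[C@@H](C)C(=O)O[C@H]2[C@@H]1OCOC | intermediate
26 | macrocyclic 9-acetate: 6-dechloro-6-epi-6,8-bis(methoxymethoxy) analogue of ptilosarcone | C=C1/C=C\[C@H](OC(C)=O)[C@]2(C)[C@H]([C@@H](C)C(=O)C[C@@H]2OC(=O)CCC)[C@H](OC(C)=O)[C@]2(OCOC)[C@@H](C)C(=O)O[C@H]2[C@@H]1OCOC | intermediate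
27 | 6-dechloro-6-epi-6-hydroxyptilosarcone (6,8-diol; C6–OH on the face opposite to the chlorine of the target) | C=C1/C=C\[C@H](OC(C)=O)[C@]2(C)[C@H]([C@@H](C)C(=O)C[C@@H]2OC(=O)CCC)[C@H](OC(C)=O)[C@]2(O)[C@@H](C)C(=O)O[C@H]2[C@@H]1O | intermediate
28 | ptilosarcone | C=C1/C=C\[C@H](OC(C)=O)[C@]2(C)[C@H]([C@@H](C)C(=O)C[C@@H]2OC(=O)CCC)[C@H](OC(C)=O)[C@]2(O)[C@@H](C)C(=O)O[C@H]2[C@H]1Cl | target

## Step count and risks

Total step count: 16. Longest linear sequence: 11 steps (1, 2, 4, 5, 10–16; the lactone branch 6–9 followed by 10–16 is also 11).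

Three steps most likely to fail:

Step 13. The new bond joins two carbons that each adjoin a fully substituted centre, in a ten-membered ring; the ketyl may simply be reduced, may be trapped 6-endo by C16 of the diene, or may give the cis ring fusion or the wrong C9 epimer. Fallback: the C9–C10 bond is made between two separate fragments and the ring is closed at C3=C4 by olefin metathesis; it sets out from 8 and 20 and comes back at 25. Vinylmagnesium bromide then Ac2O (THF, −78 °C) turns 8 into the vinyl carbinol acetate F1, and 1 M aq. HCl/THF followed by Et3N gives the ring A enone F2. Stille coupling of 20 with tributyl(vinyl)stannane (Pd(PPh3)4, CuI, DMF, 50 °C) gives the butadienyl lactone F3, whose dioxolane is hydrolysed (1 M aq. HCl/THF) to the aldehyde F4. SmI2 (THF/MeOH, −78 °C) joins F4 (2 equiv) to F2 to give the open-chain hydroxy ketone F5, and the second-generation Grubbs catalyst (H2IMes)(PCy3)Cl2Ru=CHPh (toluene, 1 mM, 80 °C) closes the ring at the Z olefin with loss of ethene, which gives 25.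

Step 8. The acceptor carbon already carries an alkoxy group and a branched chain, so the intermolecular radical addition may be slow, and the vinyl bromide or the acetal C–H bonds of the substrate may compete. Fallback: C9 is brought in one oxidation level lower by the ketone-sensitised photo-addition of methanol; it sets out from 17 and comes back at 19. Irradiation of 17 (350 nm) in methanol with benzophenone adds the hydroxymethyl radical to C8 anti to the side chain and gives the hydroxymethyl lactone F6. PhI(OAc)2 with 2,2,6,6-tetramethylpiperidin-1-oxyl (CH2Cl2, rt) oxidises it at once to the aldehyde F7, before the primary alcohol can translactonise. 1,2-Bis(trimethylsilyloxy)ethane with Me3SiOTf (cat., CH2Cl2, −78 °C) then gives 19.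

Step 16. Direct displacement at the hindered secondary allylic C6 may lose to SN2′ attack at the open C16 terminus, which gives the 16-chloro-5(6)-ene isomer. Fallback: that transposed isomer is made on purpose and chlorine is returned to C6 by a [2,3]-sigmatropic shift; it sets out from 27 and comes back at 28. SOCl2 (Et2O, 0 °C) converts 27 with allylic transposition into the primary 16-chloride F8. PhSeH with i-Pr2NEt (DMF, 0 °C) displaces the chloride to give the allylic selenide F9. N-Chlorosuccinimide (CH2Cl2, −20 °C) chlorinates selenium, and the [2,3] shift delivers chlorine to C6 and restores the 5(16)-methylene, which gives 28.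

Further compounds
F1 | step 13 | ring A vinyl carbinol acetate: 11 with CH=CH2 in place of C≡CH (same configuration) | C=C[C@H](OC(C)=O)[C@]1(C)[C@H]([C@H](C)C(O[Si](C(C)C)(C(C)C)C(C)C)=C[C@@H]1OC(=O)CCC)Br
F2 | step 13 | ring A enone: 2-methylcyclohex-2-enone with the C15 methyl and the (S)-1-acetoxyallyl group on briarane C1 and the butanoate on C14 | C=C[C@H](OC(C)=O)[C@]1(C)C=C(C)C(=O)C[C@@H]1OC(=O)CCC
F3 | step 13 | butadienyl lactone: 20 with CH=CH2 in place of Br | C=CC(=C)[C@@H](OCOC)[C@@H]1OC(=O)[C@H](C)[C@@]1(OCOC)C2OCCO2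
F4 | step 13 | butadienyl lactone aldehyde: F3 with CHO in place of the dioxolanyl group | C=CC(=C)[C@@H](OCOC)[C@@H]1OC(=O)[C@H](C)[C@@]1(OCOC)C=O
F5 | step 13 | open-chain hydroxy ketone: 25 without the C3–C4 bond (terminal CH=CH2 on C2 and on C5) | C=C[C@H](OC(C)=O)[C@]2(C)[C@H]([C@@H](C)C(=O)C[C@@H]2OC(=O)CCC)[C@H](O)[C@]2(OCOC)[C@@H](C)C(=O)O[C@H]2[C@H](OCOC)C(=C)C=C
F6 | step 8 | hydroxymethyl lactone: 19 with CH2OH in place of the dioxolanyl group | C=C(Br)[C@@H](OCOC)[C@@H]1OC(=O)C[C@@]1(OCOC)CO
F7 | step 8 | formyl lactone: 19 with CHO in place of the dioxolanyl group | C=C(Br)[C@@H](OCOC)[C@@H]1OC(=O)C[C@@]1(OCOC)C=O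
F8 | step 16 | 16-chloro-5(6)-ene isomer of ptilosarcone (chlorine on C16; C5=C6 with C4 and C7 cis) | C[C@H]1C(=O)O[C@@H](\C=C(CCl)/C=C\[C@H](OC(C)=O)[C@]3(C)[C@H]([C@@H](C)C(=O)C[C@@H]3OC(=O)CCC)[C@@H]2OC(C)=O)[C@@]12O
F9 | step 16 | 16-(phenylselanyl)-5(6)-ene: F8 with SePh in place of Cl | C[C@H]1C(=O)O[C@@H](\C=C(C[Se]c4ccccc4)/C=C\[C@H](OC(C)=O)[C@]3(C)[C@H]([C@@H](C)C(=O)C[C@@H]3OC(=O)CCC)[C@@H]2OC(C)=O)[C@@]12O
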